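I chose to reckon the small part and let L follow from it, because L led each earlier run at its last reading.

| flask | E | X | remark | time |
|---|---|---|---|---|
| larch | 0.42 M | 0.05 mol% | run made earlier |  |
| birch | 0.63 M | 0.05 mol% | run made earlier |  |
| maple | 0.84 M | 0.075 mol% | run made earlier |  |
| flask | 0.84 M | 0.05 mol% |  | 5.0 d |

| run | time / d | G / % | E / % | Z / % | L / % | D / % |
|---|---|---|---|---|---|---|
| larch | 0.208 | 0 | 93.3 | 0 | 6.7 | 0 |
| larch | 0.625 | 1.7 | 80.3 | 0.6 | 17.8 | 0 |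
| larch | 1.04 | 1.9 | 68.6 | 0.5 | 27.1 | 0 |
| larch | 1.67 | 3.4 | 53.9 | 2.0 | 38.9 | 0.6 |
| larch | 2.50 | 4.4 | 39.5 | 3.8 | 50.1 | 2.0 |
| larch | 3.00 | 4.0 | 33.0 | 4.8 | 55.5 | 2.4 |
| larch | 4.00 | 4.9 | 22.5 | 5.8 | 62.7 | 4.6 |
| birch | 0.625 | 2.1 | 80.2 | 0.3 | 17.5 | 0 |
| birch | 1.25 | 4.2 | 61.9 | 2.2 | 31.3 | 1.0 |
| birch | 1.67 | 4.7 | 51.0 | 3.3 | 38.9 | 2.1 |
| birch | 2.50 | 5.6 | 36.5 | 5.2 | 48.6 | 4.8 |
| birch | 3.00 | 5.8 | 29.4 | 6.5 | 53.6 | 6.0 |
| birch | 4.00 | 5.8 | 19.3 | 7.6 | 59.5 | 7.7 |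
| maple | 0.333 | 1.9 | 87.8 | 0.6 | 10.2 | 0 |
| maple | 1.04 | 5.8 | 62.5 | 3.1 | 26.5 | 2.2 |
| maple | 1.67 | 7.3 | 44.7 | 5.3 | 36.5 | 6.0 |
| maple | 3.00 | 7.6 | 21.1 | 9.3 | 48.0 | 13.2 |
| maple | 4.00 | 7.9 | 12.4 | 11.1 | 52.1 | 17.0 |

(scatter of a reading: 0.3 percentage points)

1. the species that holds most of what was charged as E, at 5.0 d (L / E / Z / D / G)
2. the largest share itself, whichever of these holds it, in percent of the E charged

How large is the side part? At 4.00 d the ratio (G + Z + D)/L read 0.355 in birch and 0.691 in maple. These stand as 1.95 to one, while the catalyst charged, loading times starting E, stands as 2.00 to one. The flask differs from maple in loading, so I scaled maple's reading by loading and took the side ratio r, the amounts (G + Z + D)/L standing at that time, as 0.461. This r is no fixed split: maple read 0.419 at 1.04 d, so it climbs with time, and a value from 4.00 d used at 5.0 d probably sets r low and L high.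

How much E remains? The first-order loss constants read 0.411 d⁻¹ in birch and 0.522 d⁻¹ in maple. Placed by catalyst charged, the flask gets 0.448 d⁻¹, which leaves E at 10.6%.

So, carrying r from 4.00 d to 5.0 d as an estimate, I put L at (spent E)/(1 + r), or 61.2%. That exceeds the 28.2% shared by G, Z and D.

The forecast said L at 60%, a point under mine, holding that the side route “scales roughly with absolute catalyst”.

The flask gave L at 59.0%.

    G ⇌ Z (K = 1.40, k = 0.0420 h⁻¹)
    E + Q ⇌ G + Q, rate k2*[E]*[Q] forward; the back reaction follows from the equilibrium constant (K = 6.10, k = 20.0 L mol⁻¹ h⁻¹)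
    L ⇌ E (k = 9.70 × 10⁻⁴ h⁻¹)
    X → Q (k = 0.0530 h⁻¹)
    Z + Q ⇌ L + Q, rate k5*[Q]*[Z] forward; the back reaction follows from the equilibrium constant (K = 1.60, k = 1.40 L mol⁻¹ h⁻¹)
    G + Q ⇌ D + Q, rate k6*[Q]*[G] forward; the back reaction follows from the equilibrium constant (K = 2.70, k = 92.0 L mol⁻¹ h⁻¹)

Q is the working form of X. In the flask, the forward half-life of L going back to E, 30 d, is long against 5.0 d, and the net flow from E to L reached 60.4% of the E charged. The flask's own r at 5.00 d was 0.504, against my 0.461. With twice the X, my scaling by loading puts r at 0.922, and holding E at the flask's 11% gives L 46.3%; that flask held 48.4%.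

(The readings are calculated for an exercise; scatter was added.)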